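**Plan**

1. Retrosynthesis: the acetate C–O is cut first. The bond between the vinylic CH and the allylic CH2 of the side chain is then cut; it is treated as C4–C5 of a 3-substituted 5,6-dihydro-2H-pyran-2-one, which opens to an α-cyclohexyl acrylic acid and (R)-2-(oxiran-2-yl)propan-2-ol.
2. Enabling feature: the CH2OAc carbon (raised to acid level = lactone C2), the two alkene carbons (C3=C4), the allylic CH2 (C5) and the carbinol C–O (C6–O1) are six contiguous atoms that close to a δ-lactone. Its endocyclic C3=C4 can only be cis, and the carboxylate sits cis to the one vinylic C–H that must be alkylated (five-membered palladacycle).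
3. Core cuts: acrylic acid → methyl ketone; then the ring C–vinyl bond at the quaternary carbon and the adjacent ring C–isopropenyl bond, back to the enone of (S)-carvone. The ring C=O is removed and the carvone ring is kept throughout.
4. Forward order: carvone isopropenyl → masked acetyl; conjugate addition and vinylation; deoxygenation; unmasking and epimerisation; enol triflate → acrylic acid; fragment union with lactone ring formation; reductive lactone opening; acetylation.
5. Stereochemistry: carvone C5 directs the isopropenyl group (trans), which directs the vinyl group (trans). C5 itself is then equilibrated to the equatorial position. The carbinol centre comes from methyl (R)-glycidate, and the alkene geometry from the lactone ring.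

Key step: step 10

Remark (assumption): the acetyl epimerisation in step 6 is taken to be thermodynamically controlled with the 1,3-diequatorial isomer favoured; every yield and selectivity below is an expectation, not a measured result.

**Step 1**
Reactants: 1 (S)-(+)-carvone
Product: 3 (5S)-5-acetyl-2-methylcyclohex-2-en-1-one, via carvone ozonide 2 (not isolated)
Conditions: O3 (1 equiv, Sudan Red 7B end point), CH2Cl2, −78 °C; PPh3, −78 °C → rt
Reagents that add atoms: ozone ([O-][O+]=O)
Why: Ozonolysis with reductive work-up, in which the electron-rich 1,1-disubstituted isopropenyl C=C should react far faster with ozone than the electron-poor conjugated enone C=C, leaving the C5 stereocentre untouched.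

**Step 2**
Reactants: 3 (5S)-5-acetyl-2-methylcyclohex-2-en-1-one
Product: 4 (5S)-2-methyl-5-(2-methyl-1,3-dioxolan-2-yl)cyclohex-2-en-1-one
Conditions: TMSOCH2CH2OTMS, TMSOTf (cat.), CH2Cl2, −78 °C; pyridine quench
Reagents that add atoms: 1,2-bis(trimethylsilyloxy)ethane (C[Si](C)(C)OCCO[Si](C)(C)C)
Why: TMSOTf-catalysed acetalisation with the bis-silyl glycol ether should take the saturated methyl ketone selectively because the conjugated carbonyl is much less electrophilic, and the aprotic, base-free, low-temperature conditions should not enolise the α-stereocentre.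

**Step 3**
Reactants: 4 (5S)-2-methyl-5-(2-methyl-1,3-dioxolan-2-yl)cyclohex-2-en-1-one
Product: 5 trimethylsilyl enol ether of the (3R,5S)-3-isopropenyl ketone
Conditions: CH2=C(Me)MgBr (1.5 equiv), CuBr·SMe2 (10 mol %), TMSCl (2 equiv), THF, −78 °C; Et3N, NaHCO3 work-up
Reagents that add atoms: isopropenylmagnesium bromide (CC(=C)[Mg]Br); chlorotrimethylsilane (C[Si](C)(C)Cl)
Why: Copper-catalysed, TMSCl-accelerated conjugate addition in which axial attack anti to the equatorial C5 substituent should set the new C3 centre trans to C5, with the enolate trapped regiospecifically as its silyl enol ether.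

**Step 4**
Reactants: 5 trimethylsilyl enol ether
Product: 8 (2R,3R,5S)-2-ethenyl-2-methyl-5-(2-methyl-1,3-dioxolan-2-yl)-3-(prop-1-en-2-yl)cyclohexan-1-one, via lithium enolate 6 (not isolated), via sulfoxide adduct 7 (not isolated)
Conditions: MeLi (1.05 equiv), THF, 0 °C; PhS(O)CH=CH2, −78 → 0 °C; AcOH quench; then CaCO3, toluene, 110 °C
Reagents that add atoms: phenyl vinyl sulfoxide (C=CS(=O)c1ccccc1)
Why: Regiospecific enolate generation from the silyl enol ether, Michael addition to phenyl vinyl sulfoxide (a vinyl cation equivalent) and thermal sulfoxide syn-elimination, the electrophile entering axially on the face anti to the neighbouring C3 isopropenyl group so that the quaternary centre should carry vinyl trans and methyl cis to isopropenyl.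

**Step 5**
Reactants: 8 vinyl ketone
Product: 10 2-[(1R,3R,4R)-4-ethenyl-4-methyl-3-(prop-1-en-2-yl)cyclohexyl]-2-methyl-1,3-dioxolane, via hydrazone 9 (not isolated)
Conditions: N2H4·H2O, KOH, diethylene glycol, 130 °C then 200 °C
Reagents that add atoms: none
Why: Wolff–Kishner reduction (Huang-Minlon procedure), tolerated because the dioxolane is base-stable, the only enolisable α-carbon is not stereogenic, and the trans-1,2-dialkenylcyclohexane lies on the stable side of the Cope equilibrium.

**Step 6**
Reactants: 10 deoxygenated ketal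
Product: 12 1-[(1S,3R,4R)-4-ethenyl-4-methyl-3-(prop-1-en-2-yl)cyclohexyl]ethan-1-one, via epimeric methyl ketone 11 (not isolated)
Conditions: 1 M HCl, THF, rt; then NaOMe (0.2 equiv), MeOH, rt; chromatography, minor epimer re-equilibrated
Reagents that add atoms: water (O)
Why: Acetal hydrolysis followed by base-mediated epimerisation through the ketone enolate, where the acetyl-bearing carbon is the only epimerisable centre and equilibrium should favour the isomer with acetyl and isopropenyl both equatorial (1,3-cis) by roughly 1 kcal/mol.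

**Step 7**
Reactants: 12 methyl ketone
Product: 14 1-[(1S,3R,4R)-4-ethenyl-4-methyl-3-(prop-1-en-2-yl)cyclohexyl]ethenyl triflate, via potassium enolate 13 (not isolated)
Conditions: KHMDS, THF, −78 °C; PhNTf2, −78 → 0 °C; NH4Cl work-up
Reagents that add atoms: N-phenylbis(trifluoromethanesulfonimide) (O=S(=O)(N(c1ccccc1)S(=O)(=O)C(F)(F)F)C(F)(F)F)
Why: Kinetic deprotonation of the methyl group and O-triflation should give the 1,1-disubstituted enol triflate without disturbing the ring α-stereocentre.

**Step 8**
Reactants: 14 enol triflate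
Product: 15 2-[(1S,3R,4R)-4-ethenyl-4-methyl-3-(prop-1-en-2-yl)cyclohexyl]prop-2-enoic acid
Conditions: Pd(OAc)2 (5 mol %), dppf (6 mol %), CO (1 atm), KOAc (4 equiv), DMF/H2O (20:1), 60 °C; acidic work-up
Reagents that add atoms: carbon monoxide ([C-]#[O+]); water (O)
Why: Palladium-catalysed hydroxycarbonylation of an enol triflate (oxidative addition, CO insertion, acyl capture), to which the isolated alkenes are inert.

**Step 9**
Reactants: 16 methyl (2R)-oxirane-2-carboxylate
Product: 18 2-[(2R)-oxiran-2-yl]propan-2-ol, via epoxy ketone 17 (not isolated)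
Conditions: MeMgCl (2.2 equiv), THF, −78 → −40 °C; sat. NH4Cl at −40 °C
Reagents that add atoms: methylmagnesium chloride (C[Mg]Cl)
Why: Double Grignard addition to the ester at a temperature where uncatalysed epoxide opening is slow, the stereocentre not taking part and the cold quench avoiding Payne rearrangement of the tertiary alkoxide.

**Step 10**
Reactants: 15 α-cyclohexyl acrylic acid; 18 2-[(2R)-oxiran-2-yl]propan-2-ol
Product: 20 (6R)-3-[(1S,3R,4R)-4-ethenyl-4-methyl-3-(prop-1-en-2-yl)cyclohexyl]-6-(2-hydroxypropan-2-yl)-5,6-dihydro-2H-pyran-2-one, via hydroxy acid 19 (not isolated)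
Conditions: Pd(OAc)2 (10 mol %), Ac-tLeu-OH (20 mol %), KOAc (1.0 equiv), 18 (2 equiv), HFIP, 40 °C
Reagents that add atoms: none
Why: Proposed new method: the potassium carboxylate of 15 binds Pd(II) and directs concerted metalation–deprotonation of the β-vinylic C–H cis to it, giving a five-membered alkenyl palladacycle whose C–Pd bond opens the K+/HFIP-activated epoxide 18 by SN2 attack at its CH2 terminus (redox-neutral), after which hydroxy acid 19 lactonises and Pd(II) is released. The closest known reaction type is the Pd(II)/mono-N-protected amino acid catalysed ortho-C–H alkylation of benzoic acids with terminal epoxides to 3,4-dihydroisocoumarins, and carboxylate-directed activation of the cis β-vinylic C–H of α-substituted acrylic acids is known from Rh(III)- and Ru(II)-catalysed annulations, so each elementary step has precedent but the combination on an acrylic acid does not. The dihydropyranone ring closes by 6-exo-trig lactonisation of the C5 hydroxyl onto the carboxyl carbon. No new stereocentre is formed: lactone C6 is the epoxide centre, untouched because attack occurs at the CH2, and the alkene geometry (carboxyl cis to the new CH2) is fixed by the palladacycle and locked by the ring. The step needs site selectivity for this one vinylic C–H over the vinyl, isopropenyl and allylic C–H bonds and over carboxylate O-alkylation, plus terminal regioselectivity at the epoxide; the carboxylate is the only directing group with a C(sp2)–H in five-membered reach, and the internal epoxide carbon is shielded by the adjacent fully substituted carbinol.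

**Step 11**
Reactants: 20 unsaturated δ-lactone
Product: 22 (2Z,5R)-2-[(1S,3R,4R)-4-ethenyl-4-methyl-3-(prop-1-en-2-yl)cyclohexyl]-6-methylhept-2-ene-1,5,6-triol, via lactol 21 (not isolated)
Conditions: DIBAL-H (5 equiv), CH2Cl2, −78 → 0 °C; Rochelle salt
Reagents that add atoms: none
Why: DIBAL-H reduction of an α,β-unsaturated lactone proceeds 1,2 via the lactol to the allylic alcohol without conjugate reduction, so the ring-derived Z geometry should be carried into the open chain.

**Step 12**
Reactants: 22 triol
Product: 23 target acetate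
Conditions: Ac2O (1.1 equiv), pyridine, CH2Cl2, 0 °C
Reagents that add atoms: acetic anhydride (CC(=O)OC(C)=O)
Why: Chemoselective acylation of the primary allylic hydroxyl, since the secondary hydroxyl is flanked by a fully substituted carbinol carbon and the tertiary hydroxyl does not acylate without DMAP.

**Compound list**

1 | (S)-(+)-carvone, (5S)-2-methyl-5-(prop-1-en-2-yl)cyclohex-2-en-1-one | CC1=CC[C@H](C(C)=C)CC1=O | starting material
2 | (5S)-2-methyl-5-(3-methyl-1,2,4-trioxolan-3-yl)cyclohex-2-en-1-one (trioxolane epimers) | CC1=CC[C@H](C2(C)OCOO2)CC1=O | intermediate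
3 | (5S)-5-acetyl-2-methylcyclohex-2-en-1-one | CC1=CC[C@H](C(C)=O)CC1=O | intermediate
4 | (5S)-2-methyl-5-(2-methyl-1,3-dioxolan-2-yl)cyclohex-2-en-1-one | CC1=CC[C@H](C2(C)OCCO2)CC1=O | intermediate
5 | trimethyl{[(3R,5S)-2-methyl-5-(2-methyl-1,3-dioxolan-2-yl)-3-(prop-1-en-2-yl)cyclohex-1-en-1-yl]oxy}silane (3,5-trans) | CC1=C(O[Si](C)(C)C)C[C@@H](C2(C)OCCO2)C[C@@H]1C(C)=C | intermediate
6 | lithium (3R,5S)-2-methyl-5-(2-methyl-1,3-dioxolan-2-yl)-3-(prop-1-en-2-yl)cyclohex-1-en-1-olate | CC1=C([O-])C[C@@H](C2(C)OCCO2)C[C@@H]1C(C)=C.[Li+] | intermediate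
7 | (2R,3R,5S)-2-methyl-5-(2-methyl-1,3-dioxolan-2-yl)-2-[2-(phenylsulfinyl)ethyl]-3-(prop-1-en-2-yl)cyclohexan-1-one (sulfur epimers) | O=S(CC[C@@]1(C)C(=O)C[C@@H](C2(C)OCCO2)C[C@@H]1C(C)=C)c1ccccc1 | intermediate
8 | (2R,3R,5S)-2-ethenyl-2-methyl-5-(2-methyl-1,3-dioxolan-2-yl)-3-(prop-1-en-2-yl)cyclohexan-1-one | C=C[C@@]1(C)C(=O)C[C@@H](C2(C)OCCO2)C[C@@H]1C(C)=C | intermediate
9 | hydrazone of 8 | C=C[C@@]1(C)C(=NN)C[C@@H](C2(C)OCCO2)C[C@@H]1C(C)=C | intermediate
10 | 2-[(1R,3R,4R)-4-ethenyl-4-methyl-3-(prop-1-en-2-yl)cyclohexyl]-2-methyl-1,3-dioxolane | C=C[C@@]1(C)CC[C@@H](C2(C)OCCO2)C[C@@H]1C(C)=C | intermediate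
11 | 1-[(1R,3R,4R)-4-ethenyl-4-methyl-3-(prop-1-en-2-yl)cyclohexyl]ethan-1-one (acetyl trans to isopropenyl) | C=C[C@@]1(C)CC[C@@H](C(C)=O)C[C@@H]1C(C)=C | intermediate
12 | 1-[(1S,3R,4R)-4-ethenyl-4-methyl-3-(prop-1-en-2-yl)cyclohexyl]ethan-1-one (acetyl cis to isopropenyl) | C=C[C@@]1(C)CC[C@H](C(C)=O)C[C@@H]1C(C)=C | intermediate
13 | potassium 1-[(1S,3R,4R)-4-ethenyl-4-methyl-3-(prop-1-en-2-yl)cyclohexyl]ethen-1-olate | C=C[C@@]1(C)CC[C@H](C(=C)[O-])C[C@@H]1C(C)=C.[K+] | intermediate
14 | 1-[(1S,3R,4R)-4-ethenyl-4-methyl-3-(prop-1-en-2-yl)cyclohexyl]ethenyl trifluoromethanesulfonate | C=C[C@@]1(C)CC[C@H](C(=C)OS(=O)(=O)C(F)(F)F)C[C@@H]1C(C)=C | intermediate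
15 | 2-[(1S,3R,4R)-4-ethenyl-4-methyl-3-(prop-1-en-2-yl)cyclohexyl]prop-2-enoic acid | C=C[C@@]1(C)CC[C@H](C(=C)C(=O)O)C[C@@H]1C(C)=C | intermediate
16 | methyl (2R)-oxirane-2-carboxylate (methyl (R)-glycidate) | COC(=O)[C@H]1CO1 | starting material
17 | 1-[(2R)-oxiran-2-yl]ethan-1-one | CC(=O)[C@H]1CO1 | intermediate
18 | 2-[(2R)-oxiran-2-yl]propan-2-ol | CC(C)(O)[C@H]1CO1 | intermediate
19 | (2Z,5R)-2-[(1S,3R,4R)-4-ethenyl-4-methyl-3-(prop-1-en-2-yl)cyclohexyl]-5,6-dihydroxy-6-methylhept-2-enoic acid | C=C[C@@]1(C)CC[C@H](/C(=C/C[C@@H](O)C(C)(C)O)C(=O)O)C[C@@H]1C(C)=C | intermediate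
20 | (6R)-3-[(1S,3R,4R)-4-ethenyl-4-methyl-3-(prop-1-en-2-yl)cyclohexyl]-6-(2-hydroxypropan-2-yl)-5,6-dihydro-2H-pyran-2-one | C=C[C@@]1(C)CC[C@H](C2=CC[C@H](C(C)(C)O)OC2=O)C[C@@H]1C(C)=C | intermediate
21 | (6R)-3-[(1S,3R,4R)-4-ethenyl-4-methyl-3-(prop-1-en-2-yl)cyclohexyl]-6-(2-hydroxypropan-2-yl)-5,6-dihydro-2H-pyran-2-ol (anomers) | C=C[C@@]1(C)CC[C@H](C2=CC[C@H](C(C)(C)O)OC2O)C[C@@H]1C(C)=C | intermediate
22 | (2Z,5R)-2-[(1S,3R,4R)-4-ethenyl-4-methyl-3-(prop-1-en-2-yl)cyclohexyl]-6-methylhept-2-ene-1,5,6-triol | C=C[C@@]1(C)CC[C@H](/C(=C/C[C@@H](O)C(C)(C)O)CO)C[C@@H]1C(C)=C | intermediate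
23 | (2Z,5R)-2-[(1S,3R,4R)-4-ethenyl-4-methyl-3-(prop-1-en-2-yl)cyclohexyl]-5,6-dihydroxy-6-methylhept-2-en-1-yl acetate (CNP0277695.1) | C=C[C@@]1(C)CC[C@H](/C(=C/C[C@@H](O)C(C)(C)O)COC(C)=O)C[C@@H]1C(=C)C | target

**Step count**

Total steps: 12. Longest linear sequence: 11 (steps 1–8 and 10–12); step 9 prepares the epoxide fragment.

**Steps most likely to fail**

Step 10 (proposed new method). The alkenyl C–H palladation may be outrun by O-alkylation of the carboxylate by the epoxide, or the catalyst may be tied up by the three other alkenes, so that no C–C bond forms. The fallback uses known chemistry, sets out from 14 and returns at 22, and forms the same vinylic CH–CH2 bond. Elimination of the triflate from 14 with LDA gives the terminal alkyne F1. Rhodium-catalysed silylformylation (Me2PhSiH, CO) places the formyl group on the internal carbon and the silyl group cis to it on the terminus, giving the (Z)-β-silyl enal F2. NaBH4 reduction gives the silyl allylic alcohol F3. Iododesilylation with NIS in HFIP, with retention, gives the (Z)-iodo allylic alcohol F4. Nickel-catalysed reductive cross-electrophile coupling of F4 with epoxide 18 (bipyridine ligand, NaI co-catalyst for terminal opening, Mn) gives triol 22, which continues with step 12.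

Step 4. Michael addition of the hindered, fully substituted enolate may be slow, and proton transfer to the adduct carbanion may return ketone or cause over-alkylation. The fallback sets out from 5 and returns at 8. MeLi cleavage, transmetalation with ZnCl2 and aldol addition to acetaldehyde (same facial preference, anti to the isopropenyl group) give the β-hydroxy ketone F5. Dehydration with the Burgess reagent, a syn-elimination that can only use the methyl hydrogens because the other neighbour is quaternary, gives vinyl ketone 8.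

Step 6. The thermodynamic bias of the epimerisation may be too small, because the unwanted epimer can relieve strain in its alternative chair, leaving a poorly separable mixture. The fallback replaces equilibration by kinetic hydride delivery, sets out from 8 and returns at 12. IBX dehydrogenation of 8 (only one α-carbon bears hydrogen) gives the enone F6. Conjugate reduction with Stryker's reagent adds hydride axially, anti to the isopropenyl-bearing carbon (the usual 3,5-trans rule), so the dioxolanyl group ends cis to isopropenyl in ketone F7. Wolff–Kishner reduction gives the ketal F8, and acid hydrolysis gives 12 without an epimerisation step.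

**Further compounds**

F1 | step 10 | (1R,2R,4S)-1-ethenyl-4-ethynyl-1-methyl-2-(prop-1-en-2-yl)cyclohexane | C=C[C@@]1(C)CC[C@H](C#C)C[C@@H]1C(C)=C
F2 | step 10 | (2Z)-3-[dimethyl(phenyl)silyl]-2-[(1S,3R,4R)-4-ethenyl-4-methyl-3-(prop-1-en-2-yl)cyclohexyl]prop-2-enal | C=C[C@@]1(C)CC[C@H](/C(C=O)=C/[Si](C)(C)c2ccccc2)C[C@@H]1C(C)=C
F3 | step 10 | (2Z)-3-[dimethyl(phenyl)silyl]-2-[(1S,3R,4R)-4-ethenyl-4-methyl-3-(prop-1-en-2-yl)cyclohexyl]prop-2-en-1-ol | C=C[C@@]1(C)CC[C@H](/C(CO)=C/[Si](C)(C)c2ccccc2)C[C@@H]1C(C)=C
F4 | step 10 | (2Z)-3-iodo-2-[(1S,3R,4R)-4-ethenyl-4-methyl-3-(prop-1-en-2-yl)cyclohexyl]prop-2-en-1-ol | C=C[C@@]1(C)CC[C@H](/C(CO)=C/I)C[C@@H]1C(C)=C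
F5 | step 4 | (2S,3R,5S)-2-(1-hydroxyethyl)-2-methyl-5-(2-methyl-1,3-dioxolan-2-yl)-3-(prop-1-en-2-yl)cyclohexan-1-one (carbinol epimers) | CC(O)[C@@]1(C)C(=O)C[C@@H](C2(C)OCCO2)C[C@@H]1C(C)=C
F6 | step 6 | (5R,6R)-6-ethenyl-6-methyl-3-(2-methyl-1,3-dioxolan-2-yl)-5-(prop-1-en-2-yl)cyclohex-2-en-1-one | C=C[C@@]1(C)C(=O)C=C(C2(C)OCCO2)C[C@@H]1C(C)=C
F7 | step 6 | (2R,3R,5R)-2-ethenyl-2-methyl-5-(2-methyl-1,3-dioxolan-2-yl)-3-(prop-1-en-2-yl)cyclohexan-1-one | C=C[C@@]1(C)C(=O)C[C@H](C2(C)OCCO2)C[C@@H]1C(C)=C
F8 | step 6 | 2-[(1S,3R,4R)-4-ethenyl-4-methyl-3-(prop-1-en-2-yl)cyclohexyl]-2-methyl-1,3-dioxolane | C=C[C@@]1(C)CC[C@H](C2(C)OCCO2)C[C@@H]1C(C)=C
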